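**Retrosynthetic overview**
- Last disconnection: the bond between chain carbon C1' and the peroxyketal carbon C6 of the 1,2-dioxane. It is made by formal insertion of the diazo carbon of the complete C16 chain into the C6–H bond of the finished dioxane core 14 (peroxycarbenium ion, then 1,2-hydride shift).
- Enabling feature: C6 carries two oxygen atoms (ring O1 and the methoxy O), so its C6–H acetal ionises to an O-stabilised cation, and the hydride shift after C–C bond formation regenerates such a cation that recaptures OMe.
- Rings: a temporary oxetane (step 5) is opened 6-exo by a C6 hydroperoxy acetal (step 7). This closes the only ring of the target, the 1,2-dioxane, and sets C3 by inversion. No ring is formed in the key step.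
- The hydroxyethyl arm left by the oxetane is oxidised to CH2CO2Me on the small core, before the union.
- Chain: Takai iodoolefination, Sonogashira coupling, oxidation, N-silyl hydrazone (the chain aldehyde carbon C1' is umpoled as a diazoalkane).

Key step: step 10

Remark: dec-9-enal, pent-4-yn-1-ol and (R)-2-(but-3-en-1-yl)oxirane are taken as commercial; locants C3–C6, O1, O2 are those of the 1,2-dioxane in the target and C1' is the chain carbon bonded to C6.

**Step 1**
Reactants: 1 dec-9-enal
Product: 2 (1E)-1-iodoundeca-1,10-diene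
Conditions: CrCl2, CHI3, dioxane/THF, 0 °C → rt
Reagents that add atoms: iodoform, IC(I)I
Why: Takai iodoolefination, in which the gem-dichromium reagent adds to the aldehyde and anti-elimination should give the (E)-vinyl iodide while the isolated terminal alkene is inert to Cr(II).

**Step 2**
Reactants: 2 (1E)-1-iodoundeca-1,10-diene; 3 pent-4-yn-1-ol
Product: 4 (6E)-hexadeca-6,15-dien-4-yn-1-ol
Conditions: Pd(PPh3)2Cl2 (cat.), CuI (cat.), Et3N, THF, rt, degassed
Reagents that add atoms: none
Why: Sonogashira coupling of a vinyl iodide with a terminal alkyne should proceed at room temperature with retention of the (E) geometry and tolerates the free alcohol and the terminal alkene.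

**Step 3**
Reactants: 4 (6E)-hexadeca-6,15-dien-4-yn-1-ol
Product: 5 (6E)-hexadeca-6,15-dien-4-ynal
Conditions: Dess–Martin periodinane, CH2Cl2, 0 °C → rt
Reagents that add atoms: none
Why: Dess–Martin oxidation stops at the aldehyde, whose alkyne is γ,δ and therefore cannot isomerise into conjugation.

**Step 4**
Reactants: 5 (6E)-hexadeca-6,15-dien-4-ynal
Product: 6 N-tert-butyldimethylsilyl hydrazone of 5
Conditions: 1,2-bis(tert-butyldimethylsilyl)hydrazine, Sc(OTf)3 (cat.), CH2Cl2, 0 °C → rt
Reagents that add atoms: 1,2-bis(tert-butyldimethylsilyl)hydrazine, CC(C)(C)[Si](C)(C)NN[Si](C)(C)C(C)(C)C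
Why: Lewis-acid-catalysed condensation of an aldehyde with the bis-silylhydrazine should give the stable N-silyl hydrazone without azine formation, a storable precursor of a non-stabilised diazoalkane.

**Step 5**
Reactants: 7 (2R)-2-(but-3-en-1-yl)oxirane
Product: 8 (2R)-2-(but-3-en-1-yl)oxetane
Conditions: Me3S(O)I, KOtBu, t-BuOH, 50 °C
Reagents that add atoms: trimethylsulfoxonium iodide, C[S+](C)(C)=O.[I-]
Why: Corey–Chaykovsky-type ring expansion, in which dimethylsulfoxonium methylide opens the epoxide at its CH2 and the alkoxide displaces DMSO (4-exo-tet), so the stereocentre is untouched and the (R)-epoxide should give the (R)-oxetane.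

**Step 6**
Reactants: 8 (2R)-2-(but-3-en-1-yl)oxetane
Product: 10 (2R)-2-(3,3-dimethoxypropyl)oxetane, via aldehyde 9 (not isolated)
Conditions: O3, CH2Cl2/MeOH, −78 °C; Me2S, −78 °C → rt; then HC(OMe)3, PPTS (cat.), rt
Reagents that add atoms: ozone, O=[O+][O-] (carbonyl oxygen of 9); trimethyl orthoformate, COC(OC)OC
Why: Ozonolysis of the terminal alkene with reductive work-up followed by PPTS-catalysed acetalisation masks the volatile aldehyde, and the oxetane should survive ozone at −78 °C and the mild acid.

**Step 7**
Reactants: 10 (2R)-2-(3,3-dimethoxypropyl)oxetane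
Product: 12 2-[(3S)-6-methoxy-1,2-dioxan-3-yl]ethan-1-ol (C6 epimers), via hydroperoxy acetal 11 (not isolated)
Conditions: anhydrous H2O2 in Et2O, CSA (cat.), CH2Cl2, 0 °C; Yb(OTf)3 (cat.), 0 °C → rt; then MeOH, rt
Reagents that add atoms: hydrogen peroxide, OO; methanol, CO (exchanges with the C6 methoxy group)
Why: Acid-catalysed perhydrolysis of the acetal gives the α-methoxy hydroperoxide, whose OOH should open the Lewis-acid-activated oxetane at its substituted carbon (6-exo-tet, the known intramolecular oxetane/hydroperoxide cyclisation) with inversion, so that the (R)-oxetane carbon becomes (3S), while C6 forms as an epimer mixture that is erased in step 10.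

**Step 8**
Reactants: 12 2-[(3S)-6-methoxy-1,2-dioxan-3-yl]ethan-1-ol
Product: 13 2-[(3S)-6-methoxy-1,2-dioxan-3-yl]acetic acid (C6 epimers)
Conditions: TEMPO (cat.), PhI(OAc)2, MeCN/H2O, 0 °C → rt
Reagents that add atoms: water, O
Why: Oxoammonium-catalysed oxidation (TEMPO/PhI(OAc)2) takes the primary alcohol through the aldehyde hydrate to the acid under non-basic conditions, which avoids Kornblum–DeLaMare cleavage of the C6–H peroxyacetal.

**Step 9**
Reactants: 13 2-[(3S)-6-methoxy-1,2-dioxan-3-yl]acetic acid
Product: 14 methyl 2-[(3S)-6-methoxy-1,2-dioxan-3-yl]acetate (C6 epimers)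
Conditions: TMSCHN2, toluene/MeOH, 0 °C
Reagents that add atoms: trimethylsilyldiazomethane, C[Si](C)(C)C=[N+]=[N-]
Why: Esterification with trimethylsilyldiazomethane is neutral and should leave the base-sensitive peroxyacetal and the C3 stereocentre untouched.

**Step 10**
Reactants: 6 N-tert-butyldimethylsilyl hydrazone of 5; 14 methyl 2-[(3S)-6-methoxy-1,2-dioxan-3-yl]acetate
Product: 16 methyl 2-[(3S,6R)-6-[(6E)-hexadeca-6,15-dien-4-yn-1-yl]-6-methoxy-1,2-dioxan-3-yl]acetate, via diazoalkane 15 (not isolated)
Conditions: 6 (1.5 equiv), PhIF2, 2-chloropyridine, CH2Cl2, −78 °C, cold filtration through basic alumina; then slow addition to 14, TMSOTf (0.2 equiv), 2,6-di-tert-butyl-4-methylpyridine (0.3 equiv), CH2Cl2, −78 → −40 °C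
Reagents that add atoms: none
Why: Proposed new method: TMSOTf ionises the C6–OMe bond of peroxyacetal 14 to a cation stabilised by ring O1 (ionisation of C6–O1 instead gives a methoxycarbenium ion that leads to the same product after 6-exo reclosure by the peroxide oxygen), the nucleophilic diazo carbon C1' of 15 adds to C6, and the β-oxy diazonium ion loses N2 with a 1,2-shift of the C6 hydride to C1', which leaves a tertiary peroxycarbenium ion that takes methoxide back from Me3SiOMe and regenerates TMSOTf. The closest known reaction types are the Lewis-acid-catalysed homologation of aldehydes with non-stabilised diazoalkanes to ketones (Büchner–Curtius–Schlotterbeck reaction, a formal insertion into the formyl C–H bond) and Lewis-acid-mediated C–C bond formation at peroxycarbenium ions generated from peroxyacetals and peroxyketals. No ring is closed, since the 1,2-dioxane is carried in from 14. C6 is the only new stereocentre and should be set, under the same Lewis-acid equilibration, by the anomeric effect (axial capture of methoxide) with the C3 and C6 carbon substituents equatorial, which is (6R) for the fixed (3S) centre. The step needs the hydride to migrate in preference to ring carbon C5, and needs the diazoalkane to reach the cation before acid destroys it and before the product ketal re-ionises; the first is secured because only the hydride shift gives a tertiary O1-stabilised cation, the second by catalytic TMSOTf, a hindered base, low temperature and slow addition of a limited excess of 15.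

**Compound list**
1 | dec-9-enal | C=CCCCCCCCC=O | starting material
2 | (1E)-1-iodoundeca-1,10-diene | C=CCCCCCCC/C=C/I | intermediate
3 | pent-4-yn-1-ol | C#CCCCO | starting material
4 | (6E)-hexadeca-6,15-dien-4-yn-1-ol | C=CCCCCCCC/C=C/C#CCCCO | intermediate
5 | (6E)-hexadeca-6,15-dien-4-ynal | C=CCCCCCCC/C=C/C#CCCC=O | intermediate
6 | (6E)-1-[2-(tert-butyldimethylsilyl)hydrazinylidene]hexadeca-6,15-dien-4-yne (N-silyl hydrazone of 5, C=N E) | C=CCCCCCCC/C=C/C#CCC/C=N/N[Si](C)(C)C(C)(C)C | intermediate
7 | (2R)-2-(but-3-en-1-yl)oxirane | C=CCC[C@@H]1CO1 | starting material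
8 | (2R)-2-(but-3-en-1-yl)oxetane | C=CCC[C@@H]1CCO1 | intermediate
9 | 3-[(2R)-oxetan-2-yl]propanal | O=CCC[C@@H]1CCO1 | intermediate (not isolated)
10 | (2R)-2-(3,3-dimethoxypropyl)oxetane | COC(OC)CC[C@@H]1CCO1 | intermediate
11 | (2R)-2-(3-hydroperoxy-3-methoxypropyl)oxetane (epimers at the acetal carbon) | COC(OO)CC[C@@H]1CCO1 | intermediate (not isolated)
12 | 2-[(3S)-6-methoxy-1,2-dioxan-3-yl]ethan-1-ol (C6 epimers) | COC1CC[C@@H](CCO)OO1 | intermediate
13 | 2-[(3S)-6-methoxy-1,2-dioxan-3-yl]acetic acid (C6 epimers) | COC1CC[C@@H](CC(=O)O)OO1 | intermediate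
14 | methyl 2-[(3S)-6-methoxy-1,2-dioxan-3-yl]acetate (C6 epimers) | COC1CC[C@@H](CC(=O)OC)OO1 | intermediate
15 | (10E)-16-diazohexadeca-1,10-dien-12-yne | C=CCCCCCCC/C=C/C#CCCC=[N+]=[N-] | intermediate (not isolated)
16 | methyl 2-[(3S,6R)-6-[(6E)-hexadeca-6,15-dien-4-yn-1-yl]-6-methoxy-1,2-dioxan-3-yl]acetate | C=CCCCCCCC/C=C/C#CCCC[C@]1(OC)CC[C@@H](CC(=O)OC)OO1 | target

**Step count and risks**
Total step count: 10. Longest linear sequence: 6 steps (7 → 8 → 10 → 12 → 13 → 14 → 16).

Step 10 (proposed new method) is the most likely to fail. The diazoalkane may be consumed by the Lewis acid or by traces of acid before it meets the low concentration of C6 cation. It may also cyclise onto its own alkyne on warming, the peroxycarbenium ion may fragment, or the product ketal may re-ionise and be homologated a second time. The fallback makes the same C1'–C6 bond by known carbanion chemistry before the peroxide exists, and sets out from 4 and 9 (9 taken from 8 by the ozonolysis of step 6, stopped after the Me2S reduction). Alcohol 4 is converted with I2, PPh3 and imidazole into (10E)-16-iodohexadeca-1,10-dien-12-yne F1. Iodine–lithium exchange (t-BuLi, Et2O, −78 °C) gives (6E)-hexadeca-6,15-dien-4-yn-1-yllithium F2. Addition of F2 to 9 gives (9E)-1-[(2R)-oxetan-2-yl]nonadeca-9,18-dien-7-yn-3-ol F3, and Dess–Martin oxidation gives (9E)-1-[(2R)-oxetan-2-yl]nonadeca-9,18-dien-7-yn-3-one F4. H2O2/MeOH with CSA and then Yb(OTf)3 should convert F4, by way of the methoxy hydroperoxy ketal (2R)-2-[(9E)-3-hydroperoxy-3-methoxynonadeca-9,18-dien-7-yn-1-yl]oxetane F5, into 2-[(3S,6R)-6-[(6E)-hexadeca-6,15-dien-4-yn-1-yl]-6-methoxy-1,2-dioxan-3-yl]ethan-1-ol F6; this is the oxetane opening of step 7, with C6 under anomeric control. TEMPO/PhI(OAc)2 then gives 2-[(3S,6R)-6-[(6E)-hexadeca-6,15-dien-4-yn-1-yl]-6-methoxy-1,2-dioxan-3-yl]acetic acid F7, and TMSCHN2 brings the sequence back to the route at 16.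

Step 7 is the second risk. The oxetane may be opened by the acetal oxygen (5-exo) or by external nucleophiles instead of by the hydroperoxide, or the opening may take on SN1 character and erode the configuration at C3. The fallback reverses the order of the two C–O bond formations and sets out from 8. Lewis-acid-promoted intermolecular opening of the oxetane by ethereal H2O2 at its substituted carbon (inversion) should give (3S)-3-hydroperoxyhept-6-en-1-ol F8. Ozonolysis in CH2Cl2/MeOH without reductive work-up gives (3S)-3,6-dihydroperoxy-6-methoxyhexan-1-ol F9. Acid-catalysed intramolecular transperoxyacetalisation in MeOH, in which the C3 hydroperoxide displaces hydrogen peroxide at C6, closes the 1,2-dioxane and comes back at 12.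

Step 5 is the third risk. The ring expansion may be slow or incomplete, and the volatile oxetane may be lost on isolation. The fallback builds the oxetane by Williamson closure and sets out from 7. Copper-catalysed opening of the epoxide with (isopropoxydimethylsilyl)methylmagnesium chloride gives (3R)-1-[dimethyl(propan-2-yloxy)silyl]hept-6-en-3-ol F10. Tamao oxidation (H2O2, KF, KHCO3) gives (3R)-hept-6-ene-1,3-diol F11. Selective tosylation of the primary alcohol gives (3R)-3-hydroxyhept-6-en-1-yl 4-methylbenzenesulfonate F12, and KOtBu closes the ring (4-exo-tet, stereocentre untouched), returning at 8.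

**Further compounds**
F1 | step 10 | (10E)-16-iodohexadeca-1,10-dien-12-yne | C=CCCCCCCC/C=C/C#CCCCI
F2 | step 10 | (6E)-hexadeca-6,15-dien-4-yn-1-yllithium | [Li]CCCC#C/C=C/CCCCCCCC=C
F3 | step 10 | (9E)-1-[(2R)-oxetan-2-yl]nonadeca-9,18-dien-7-yn-3-ol (carbinol epimers) | C=CCCCCCCC/C=C/C#CCCCC(O)CC[C@@H]1CCO1
F4 | step 10 | (9E)-1-[(2R)-oxetan-2-yl]nonadeca-9,18-dien-7-yn-3-one | C=CCCCCCCC/C=C/C#CCCCC(=O)CC[C@@H]1CCO1
F5 | step 10 | (2R)-2-[(9E)-3-hydroperoxy-3-methoxynonadeca-9,18-dien-7-yn-1-yl]oxetane | C=CCCCCCCC/C=C/C#CCCCC(OC)(OO)CC[C@@H]1CCO1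
F6 | step 10 | 2-[(3S,6R)-6-[(6E)-hexadeca-6,15-dien-4-yn-1-yl]-6-methoxy-1,2-dioxan-3-yl]ethan-1-ol | C=CCCCCCCC/C=C/C#CCCC[C@]1(OC)CC[C@@H](CCO)OO1
F7 | step 10 | 2-[(3S,6R)-6-[(6E)-hexadeca-6,15-dien-4-yn-1-yl]-6-methoxy-1,2-dioxan-3-yl]acetic acid | C=CCCCCCCC/C=C/C#CCCC[C@]1(OC)CC[C@@H](CC(=O)O)OO1
F8 | step 7 | (3S)-3-hydroperoxyhept-6-en-1-ol | C=CCC[C@H](OO)CCO
F9 | step 7 | (3S)-3,6-dihydroperoxy-6-methoxyhexan-1-ol (C6 epimers) | COC(OO)CC[C@H](OO)CCO
F10 | step 5 | (3R)-1-[dimethyl(propan-2-yloxy)silyl]hept-6-en-3-ol | C=CCC[C@@H](O)CC[Si](C)(C)OC(C)C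
F11 | step 5 | (3R)-hept-6-ene-1,3-diol | C=CCC[C@@H](O)CCO
F12 | step 5 | (3R)-3-hydroxyhept-6-en-1-yl 4-methylbenzenesulfonate | C=CCC[C@@H](O)CCOS(=O)(=O)c1ccc(C)cc1
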